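**Strategy.** The route rests on disconnecting C5–C6, the bond between the Z-configured C4=C5 alkene and the γ-carbon of the butenolide. C6 is bonded to sp2 C5 and is also the acidic γ-position of the C6–C7=C11–C12 lactone, whose deprotonation gives an aromatic 2-oxidofuran. A palladium-catalysed dienolate–alkenyl iodide coupling uses exactly this: in one operation it forms C5–C6, closes the ten-membered carbocycle on the intact butenolide and sets C6 under control of C8. The precursor is an open-chain 4-alkylbutenolide with an unsubstituted C6 methylene, silyl ethers at C8 and C13, a PMB ether at C1, the C10 methylidene and a terminal (Z)-alkenyl iodide at C5.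

Key step: step 13

Remark: name and SMILES of the target agree (1β-OH = 1R, 6α-O = 6R, 8α-OAc = 8S, 4Z) and germacrane numbering is used throughout; it is assumed that in the oxazaborolidine reduction the α-branched alkenyl group acts as the larger ketone substituent; C13 is carried as a triisopropylsilyl ether, which comes in one step from a commercial chloromethyl silyl ether and shields C11 better than a smaller silyl group.

**Step 1**
Reactants: 1 propargyl alcohol
Product: 3 (Z)-3-iodo-2-methylprop-2-en-1-ol, via alkenylmagnesium chelate 2 (not isolated)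
Conditions: MeMgBr (2.5 equiv), CuI (10 mol %), Et2O, −10 °C → rt; then I2, −20 → 0 °C
Reagents that add atoms: methylmagnesium bromide, C[Mg]Br; iodine, II
Why: Copper-catalysed anti-carbomagnesiation of the propargylic alkoxide puts methyl on C4 and magnesium on C5 cis to the CH2O group in a five-membered chelate, and iodinolysis with retention should give only the Z iodide.

**Step 2**
Reactants: 3 (Z)-3-iodo-2-methylprop-2-en-1-ol
Product: 4 (Z)-3-bromo-1-iodo-2-methylprop-1-ene
Conditions: PBr3 (0.4 equiv), Et2O, 0 °C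
Reagents that add atoms: phosphorus tribromide, BrP(Br)Br
Why: Bromide displaces the activated primary allylic oxygen by SN2 substitution, leaving the alkene geometry untouched.

**Step 3**
Reactants: 5 3-methylbut-3-en-2-one; 4 (Z)-3-bromo-1-iodo-2-methylprop-1-ene
Product: 7 (6Z)-7-iodo-2,6-dimethylhepta-1,6-dien-3-one, via lithium dienolate 6 (not isolated)
Conditions: LiN(i-Pr)2 (1.1 equiv), THF, −78 °C; then 4 (0.85 equiv), DMPU, −78 → −30 °C
Reagents that add atoms: none
Why: Kinetic deprotonation of the methyl ketone gives the cross-conjugated enolate, whose C-alkylation by the reactive allylic bromide (enolate allylation) forms C2–C3.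

**Step 4**
Reactants: 7 (6Z)-7-iodo-2,6-dimethylhepta-1,6-dien-3-one
Product: 8 (3R,6Z)-7-iodo-2,6-dimethylhepta-1,6-dien-3-ol
Conditions: (S)-2-methyl-CBS-oxazaborolidine (20 mol %), catecholborane (1.5 equiv), toluene, −78 °C
Reagents that add atoms: none
Why: In this Corey–Bakshi–Shibata reduction the isopropenyl group takes the large-substituent position, so the (S)-catalyst should deliver hydride to give the 1R carbinol; catecholborane at low temperature avoids hydroboration and conjugate reduction.

**Step 5**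
Reactants: 8 (3R,6Z)-7-iodo-2,6-dimethylhepta-1,6-dien-3-ol
Product: 10 (3R,6Z)-7-iodo-3-(4-methoxybenzyloxy)-2,6-dimethylhepta-1,6-diene, via sodium alkoxide 9 (not isolated)
Conditions: NaH, THF–DMF, 0 °C; then PMBCl, n-Bu4NI (cat.), 0 °C → rt
Reagents that add atoms: 4-methoxybenzyl chloride, COc1ccc(CCl)cc1
Why: Williamson etherification at oxygen does not touch the C1 stereocentre, and the alkenyl iodide has no hydrogen placed for elimination.

**Step 6**
Reactants: 10 (3R,6Z)-7-iodo-3-(4-methoxybenzyloxy)-2,6-dimethylhepta-1,6-diene; 11 ethyl glyoxylate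
Product: 12 ethyl (2S,5R,8Z)-2-hydroxy-9-iodo-5-(4-methoxybenzyloxy)-8-methyl-4-methylidenenon-8-enoate
Conditions: (S)-BINOL (10 mol %), TiCl2(O-i-Pr)2 (10 mol %), 4 Å MS, CH2Cl2, −30 → 0 °C; 11 freshly distilled (3 equiv)
Reagents that add atoms: none
Why: In this catalytic asymmetric glyoxylate–ene reaction the terminal carbon of the 1,1-disubstituted alkene (C9) bonds to the aldehyde carbon (C8) while a methyl hydrogen passes to oxygen, moving the alkene to C10=C14; the catalyst from (S)-BINOL and TiCl2(O-i-Pr)2 should set 8S, the 1R ether is expected to be its matched partner, and the trisubstituted iodoalkene is too electron-poor to compete.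

**Step 7**
Reactants: 12 ethyl (2S,5R,8Z)-2-hydroxy-9-iodo-5-(4-methoxybenzyloxy)-8-methyl-4-methylidenenon-8-enoate
Product: 13 ethyl (2S,5R,8Z)-2-(tert-butyldimethylsilyloxy)-9-iodo-5-(4-methoxybenzyloxy)-8-methyl-4-methylidenenon-8-enoate
Conditions: TBSCl, imidazole, DMF, rt
Reagents that add atoms: tert-butyldimethylsilyl chloride, CC(C)(C)[Si](C)(C)Cl
Why: Imidazole-promoted silylation of the secondary alcohol proceeds at oxygen without touching C8.

**Step 8**
Reactants: 13 ethyl (2S,5R,8Z)-2-(tert-butyldimethylsilyloxy)-9-iodo-5-(4-methoxybenzyloxy)-8-methyl-4-methylidenenon-8-enoate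
Product: 14 (2S,5R,8Z)-2-(tert-butyldimethylsilyloxy)-9-iodo-N-methoxy-5-(4-methoxybenzyloxy)-N,8-dimethyl-4-methylidenenon-8-enamide
Conditions: MeNH(OMe)·HCl (3 equiv), i-PrMgCl (6 equiv), THF, −20 °C (amide preformed); then 13, −20 → 0 °C
Reagents that add atoms: N,O-dimethylhydroxylamine hydrochloride, CNOC.Cl
Why: Aminolysis of the ester by the preformed chloromagnesium amide (Weinreb amide formation) uses a nucleophile too weakly basic to enolise C8 or to exchange with the alkenyl iodide.

**Step 9**
Reactants: 14 (2S,5R,8Z)-2-(tert-butyldimethylsilyloxy)-9-iodo-N-methoxy-5-(4-methoxybenzyloxy)-N,8-dimethyl-4-methylidenenon-8-enamide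
Product: 15 (3S,6R,9Z)-3-(tert-butyldimethylsilyloxy)-1-chloro-10-iodo-6-(4-methoxybenzyloxy)-9-methyl-5-methylidenedec-9-en-2-one
Conditions: ICH2Cl (3 equiv), MeLi·LiBr (2.8 equiv, slow addition), THF, −78 °C; then sat. aq. NH4Cl
Reagents that add atoms: chloroiodomethane, ClCI
Why: Chloromethyllithium generated in the presence of the amide adds once (carbenoid homologation of a Weinreb amide), the ketone being released only on quenching; iodine–lithium exchange at ICH2Cl should far outpace exchange at the alkenyl iodide, and C8 is not enolised at −78 °C.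

**Step 10**
Reactants: 16 allyl 2-(diethoxyphosphoryl)acetate
Product: 18 allyl 2-(diethoxyphosphoryl)-3-(triisopropylsilyloxy)propanoate (racemic), via sodium phosphonoenolate 17 (not isolated)
Conditions: NaH (1.0 equiv), THF, 0 °C; then (i-Pr)3SiOCH2Cl (0.95 equiv), 0 °C → rt
Reagents that add atoms: (triisopropylsiloxy)methyl chloride, ClCO[Si](C(C)C)(C(C)C)C(C)C
Why: C-alkylation of the stabilised phosphonate carbanion by the chloromethyl ether installs C13 with its oxygen already silylated.

**Step 11**
Reactants: 18 allyl 2-(diethoxyphosphoryl)-3-(triisopropylsilyloxy)propanoate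
Product: 19 2-(diethoxyphosphoryl)-3-(triisopropylsilyloxy)propanoic acid (racemic)
Conditions: Pd(PPh3)4 (3 mol %), morpholine (3 equiv), THF, rt; aq. KHSO4 work-up
Reagents that add atoms: none
Why: In this Tsuji–Trost deallylation zerovalent palladium ionises the allyl ester and morpholine traps the allyl group, which frees the acid without the hydroxide that could provoke β-elimination of the silyloxy group.

**Step 12**
Reactants: 15 (3S,6R,9Z)-3-(tert-butyldimethylsilyloxy)-1-chloro-10-iodo-6-(4-methoxybenzyloxy)-9-methyl-5-methylidenedec-9-en-2-one; 19 2-(diethoxyphosphoryl)-3-(triisopropylsilyloxy)propanoic acid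
Product: 21 4-[(1S,4R,7Z)-1-(tert-butyldimethylsilyloxy)-8-iodo-4-(4-methoxybenzyloxy)-7-methyl-3-methylideneoct-7-en-1-yl]-3-[(triisopropylsilyloxy)methyl]furan-2(5H)-one, via acyloxy ketone 20 (not isolated)
Conditions: 19 (1.3 equiv), Cs2CO3 (0.65 equiv), DMF, 0 °C → rt; then LiCl, DBU, MeCN, 0 °C → rt
Reagents that add atoms: none
Why: Carboxylate SN2 displacement of the α-chloro ketone forms C6–O, and the phosphonate carbanion of 20 then closes on the C7 ketone by intramolecular Horner–Wadsworth–Emmons olefination (Masamune–Roush conditions) to give the C7=C11 butenolide; loss of silanolate from the carbanion is a reversible retro-oxa-Michael event whereas the olefination is irreversible.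

**Step 13**
Reactants: 21 4-[(1S,4R,7Z)-1-(tert-butyldimethylsilyloxy)-8-iodo-4-(4-methoxybenzyloxy)-7-methyl-3-methylideneoct-7-en-1-yl]-3-[(triisopropylsilyloxy)methyl]furan-2(5H)-one
Product: 23 (1R,6R,8S,4Z)-8-(tert-butyldimethylsilyloxy)-1-(4-methoxybenzyloxy)-13-(triisopropylsilyloxy)germacra-4,7(11),10(14)-trien-12,6-olide, via cesium oxidofuran 22 (not isolated)
Conditions: Pd(OAc)2 (10 mol %), DPEphos (12 mol %), Cs2CO3 (2 equiv), degassed toluene, 60 °C, 21 added over 10 h (final 2 mM)
Reagents that add atoms: none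
Why: Proposed new method: zerovalent palladium (formed in the flask from Pd(OAc)2 and the diphosphine) inserts into the C5–I bond with retention of the Z geometry, Cs2CO3 turns the butenolide into the aromatic cesium 2-oxidofuran 22, this replaces iodide on divalent palladium and binds through C6, and C–C reductive elimination forms C5–C6. The closest known reaction types are the intermolecular palladium-catalysed γ-arylation of butenolide dienolates and the intramolecular alkenylation of ketone enolates by (Z)-alkenyl iodides, which so far closes only common rings, so a macrocyclic γ-alkenylation is without precedent. The ten-membered carbocycle closes at the metal, by reductive elimination from an eleven-membered palladacycle and not by a Baldwin-type attack; the Z alkene already holds C3 and C6 on one side, and slow addition keeps the coupling intramolecular. C6 is created in this elimination under control of C8: allylic strain against the C13 substituent should keep H8 in the butenolide plane, C9 and the silyloxy group then lie on opposite faces, and only bonding of C5 to the face anti to C9 gives an unstrained ring (torsions of like sign about C6–C7 and C7–C8), which is the 6R configuration. The step needs γ- over α-coupling, secured by the fully substituted C11 and its bulky silyloxymethyl group, and it needs enolate capture to outrun 6-exo carbopalladation of the C10=C14 alkene, which the chelating diphosphine with iodide retained on palladium in toluene should ensure by leaving no free coordination site. C13 carries a silyl ether and not an acetate because the oxidofuran would expel a good leaving group from that position.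

**Step 14**
Reactants: 23 (1R,6R,8S,4Z)-8-(tert-butyldimethylsilyloxy)-1-(4-methoxybenzyloxy)-13-(triisopropylsilyloxy)germacra-4,7(11),10(14)-trien-12,6-olide
Product: 24 (1R,6R,8S,4Z)-8,13-dihydroxy-1-(4-methoxybenzyloxy)germacra-4,7(11),10(14)-trien-12,6-olide
Conditions: HF·pyridine, pyridine, THF, 0 °C → rt
Reagents that add atoms: none
Why: Fluoride-driven desilylation removes both silyl ethers under buffered, non-basic conditions, so C6 is not deprotonated and the PMB ether survives; the 8-hydroxyl cannot translactonise because the tetrahedral intermediate would hold the C7=C11 bond at a bridgehead.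

**Step 15**
Reactants: 24 (1R,6R,8S,4Z)-8,13-dihydroxy-1-(4-methoxybenzyloxy)germacra-4,7(11),10(14)-trien-12,6-olide
Product: 25 (1R,6R,8S,4Z)-8,13-diacetoxy-1-(4-methoxybenzyloxy)germacra-4,7(11),10(14)-trien-12,6-olide
Conditions: Ac2O, pyridine, DMAP (cat.), CH2Cl2, 0 °C
Reagents that add atoms: acetic anhydride, CC(=O)OC(C)=O
Why: Nucleophile-catalysed acylation esterifies both hydroxyls; the weak amine base at 0 °C should not form the oxidofuran that would expel the new C13 acetate.

**Step 16**
Reactants: 25 (1R,6R,8S,4Z)-8,13-diacetoxy-1-(4-methoxybenzyloxy)germacra-4,7(11),10(14)-trien-12,6-olide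
Product: 26 8α,13-diacetoxy-1β-hydroxygermacra-4,7(11),10(14)-trien-6α,12-olide (1R,6R,8S,4Z)
Conditions: DDQ (1.5 equiv), CH2Cl2–pH 7 buffer (10:1), 0 °C
Reagents that add atoms: none
Why: Oxidative cleavage of the PMB ether (hydride abstraction, then hydrolysis of the oxocarbenium ion) runs under neutral conditions that spare the acetates, the butenolide and the alkenes, and the C1–O bond is never broken.

**Compound list**

1 | propargyl alcohol | C#CCO | starting material
2 | alkenylmagnesium chelate (4-methyl-2,5-dihydro-1,2-oxamagnesole) | CC1=C[Mg]OC1 | intermediate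
3 | (Z)-3-iodo-2-methylprop-2-en-1-ol | I/C=C(/C)CO | intermediate
4 | (Z)-3-bromo-1-iodo-2-methylprop-1-ene | I/C=C(/C)CBr | intermediate
5 | 3-methylbut-3-en-2-one | CC(=C)C(C)=O | starting material
6 | lithium 3-methylbuta-1,3-dien-2-olate | [Li+].[O-]C(=C)C(C)=C | intermediate
7 | (6Z)-7-iodo-2,6-dimethylhepta-1,6-dien-3-one | I/C=C(/C)CCC(=O)C(C)=C | intermediate
8 | (3R,6Z)-7-iodo-2,6-dimethylhepta-1,6-dien-3-ol | I/C=C(/C)CC[C@@H](O)C(C)=C | intermediate
9 | sodium (3R,6Z)-7-iodo-2,6-dimethylhepta-1,6-dien-3-olate | I/C=C(/C)CC[C@@H]([O-])C(C)=C.[Na+] | intermediate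
10 | (3R,6Z)-7-iodo-3-(4-methoxybenzyloxy)-2,6-dimethylhepta-1,6-diene | I/C=C(/C)CC[C@@H](OCc1ccc(OC)cc1)C(C)=C | intermediate
11 | ethyl glyoxylate | CCOC(=O)C=O | starting material
12 | ethyl (2S,5R,8Z)-2-hydroxy-9-iodo-5-(4-methoxybenzyloxy)-8-methyl-4-methylidenenon-8-enoate | I/C=C(/C)CC[C@@H](OCc1ccc(OC)cc1)C(=C)C[C@H](O)C(=O)OCC | intermediate
13 | ethyl (2S,5R,8Z)-2-(tert-butyldimethylsilyloxy)-9-iodo-5-(4-methoxybenzyloxy)-8-methyl-4-methylidenenon-8-enoate | I/C=C(/C)CC[C@@H](OCc1ccc(OC)cc1)C(=C)C[C@H](O[Si](C)(C)C(C)(C)C)C(=O)OCC | intermediate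
14 | (2S,5R,8Z)-2-(tert-butyldimethylsilyloxy)-9-iodo-N-methoxy-5-(4-methoxybenzyloxy)-N,8-dimethyl-4-methylidenenon-8-enamide | I/C=C(/C)CC[C@@H](OCc1ccc(OC)cc1)C(=C)C[C@H](O[Si](C)(C)C(C)(C)C)C(=O)N(C)OC | intermediate
15 | (3S,6R,9Z)-3-(tert-butyldimethylsilyloxy)-1-chloro-10-iodo-6-(4-methoxybenzyloxy)-9-methyl-5-methylidenedec-9-en-2-one | I/C=C(/C)CC[C@@H](OCc1ccc(OC)cc1)C(=C)C[C@H](O[Si](C)(C)C(C)(C)C)C(=O)CCl | intermediate
16 | allyl 2-(diethoxyphosphoryl)acetate | C=CCOC(=O)CP(=O)(OCC)OCC | starting material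
17 | sodium enolate of allyl 2-(diethoxyphosphoryl)acetate | [Na+].C=CCOC(=O)[CH-]P(=O)(OCC)OCC | intermediate
18 | allyl 2-(diethoxyphosphoryl)-3-(triisopropylsilyloxy)propanoate (racemic) | C=CCOC(=O)C(CO[Si](C(C)C)(C(C)C)C(C)C)P(=O)(OCC)OCC | intermediate
19 | 2-(diethoxyphosphoryl)-3-(triisopropylsilyloxy)propanoic acid (racemic) | OC(=O)C(CO[Si](C(C)C)(C(C)C)C(C)C)P(=O)(OCC)OCC | intermediate
20 | (3S,6R,9Z)-3-(tert-butyldimethylsilyloxy)-10-iodo-6-(4-methoxybenzyloxy)-9-methyl-5-methylidene-2-oxodec-9-en-1-yl 2-(diethoxyphosphoryl)-3-(triisopropylsilyloxy)propanoate | I/C=C(/C)CC[C@@H](OCc1ccc(OC)cc1)C(=C)C[C@H](O[Si](C)(C)C(C)(C)C)C(=O)COC(=O)C(CO[Si](C(C)C)(C(C)C)C(C)C)P(=O)(OCC)OCC | intermediate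
21 | 4-[(1S,4R,7Z)-1-(tert-butyldimethylsilyloxy)-8-iodo-4-(4-methoxybenzyloxy)-7-methyl-3-methylideneoct-7-en-1-yl]-3-[(triisopropylsilyloxy)methyl]furan-2(5H)-one | I/C=C(/C)CC[C@@H](OCc1ccc(OC)cc1)C(=C)C[C@H](O[Si](C)(C)C(C)(C)C)C2=C(CO[Si](C(C)C)(C(C)C)C(C)C)C(=O)OC2 | intermediate
22 | cesium 2-oxidofuran of 21 (cesium 4-alkyl-3-[(triisopropylsilyloxy)methyl]furan-2-olate) | I/C=C(/C)CC[C@@H](OCc1ccc(OC)cc1)C(=C)C[C@H](O[Si](C)(C)C(C)(C)C)c2coc([O-])c2CO[Si](C(C)C)(C(C)C)C(C)C.[Cs+] | intermediate
23 | (1R,6R,8S,4Z)-8-(tert-butyldimethylsilyloxy)-1-(4-methoxybenzyloxy)-13-(triisopropylsilyloxy)germacra-4,7(11),10(14)-trien-12,6-olide | C=C1C[C@H](O[Si](C)(C)C(C)(C)C)C2=C(CO[Si](C(C)C)(C(C)C)C(C)C)C(=O)O[C@@H]2/C=C(/C)CC[C@H]1OCc3ccc(OC)cc3 | intermediate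
24 | (1R,6R,8S,4Z)-8,13-dihydroxy-1-(4-methoxybenzyloxy)germacra-4,7(11),10(14)-trien-12,6-olide | C=C1C[C@H](O)C2=C(CO)C(=O)O[C@@H]2/C=C(/C)CC[C@H]1OCc3ccc(OC)cc3 | intermediate
25 | (1R,6R,8S,4Z)-8,13-diacetoxy-1-(4-methoxybenzyloxy)germacra-4,7(11),10(14)-trien-12,6-olide | C=C1C[C@H](OC(C)=O)C2=C(COC(C)=O)C(=O)O[C@@H]2/C=C(/C)CC[C@H]1OCc3ccc(OC)cc3 | intermediate
26 | 8α,13-diacetoxy-1β-hydroxygermacra-4,7(11),10(14)-trien-6α,12-olide | C=C1C[C@H](OC(C)=O)C2=C(COC(C)=O)C(=O)O[C@@H]2/C=C(/C)CC[C@H]1O | target

**Step count.** Total: 16 steps. Longest linear sequence: 14 steps (steps 1–9 and 12–16); steps 10–11 prepare the phosphonate acid.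

**Steps most likely to fail**

1. Step 13. The alkenylpalladium intermediate may insert the C10=C14 alkene (6-exo carbopalladation) faster than it is captured by the oxidofuran. Other possible failures are intermolecular coupling, loss of silanolate from C13 of the oxidofuran, further deprotonation of the product with alkene migration, and bonding of C5 to the wrong face of C6. C6 stays epimerizable through the oxidofuran, so an unfavourable kinetic outcome at that centre could be corrected by base equilibration. Fallback with known chemistry, setting out from 21 and returning at 23: 21 would be O-silylated (TIPSOTf, Et3N, CH2Cl2, 0 °C) to the 2-(triisopropylsilyloxy)furan F1. Sensitised photooxygenation (O2, hν, tetraphenylporphyrin, CH2Cl2, −78 °C) would convert the electron-rich furan selectively into the γ-hydroxybutenolide F2 with loss of the silyl group. O-methylation of its ring-opened carboxylate (MeI, K2CO3, DMF, 0 °C) would give the (Z)-formyl methyl ester F3. An intramolecular Nozaki–Hiyama–Kishi reaction (CrCl2, NiCl2 cat., DMSO–THF, rt, high dilution) would then add the C5 alkenylchromium to the C6 aldehyde, and the resulting alkoxide would lactonise onto the neighbouring ester to give 23, with the C6 configuration again resting on ring conformation and base equilibration.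

2. Step 6. The existing 1R ether centre and the catalyst may turn out mismatched, or the ether oxygen may bind titanium, giving a slow ene reaction and poor facial selectivity at C8. Fallback, setting out from 10 (with 11) and returning at 12: the ene reaction would be run with the enantiomeric catalyst from (R)-BINOL and TiCl2(O-i-Pr)2, then the matched pairing, to give the 8R hydroxy ester F4. Mitsunobu inversion (4-nitrobenzoic acid, PPh3, DIAD, THF, 0 °C) would give the 8S 4-nitrobenzoate F5, and mild ethanolysis (K2CO3, EtOH, 0 °C) would release 12.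

3. Step 9. Iodine–lithium exchange at the C5 alkenyl iodide or a second addition of the carbenoid may compete with the single homologation. Fallback without any organolithium, setting out from 13 and returning at 15 (14 is bypassed): ester 13 would be treated with dimethylsulfoxonium methylide (Me3S(O)I, KOt-Bu, THF, rt → 50 °C) to give the β-keto sulfoxonium ylide F6. Protonation and chloride displacement of dimethyl sulfoxide (LiCl, MsOH 1 equiv, THF, 60 °C) would give 15.

**Further compounds**

F1 | step 13 | 2-(triisopropylsilyloxy)furan from 21: {4-[(1S,4R,7Z)-1-(tert-butyldimethylsilyloxy)-8-iodo-4-(4-methoxybenzyloxy)-7-methyl-3-methylideneoct-7-en-1-yl]-3-[(triisopropylsilyloxy)methyl]furan-2-yl}oxy-triisopropylsilane | I/C=C(/C)CC[C@@H](OCc1ccc(OC)cc1)C(=C)C[C@H](O[Si](C)(C)C(C)(C)C)c2coc(O[Si](C(C)C)(C(C)C)C(C)C)c2CO[Si](C(C)C)(C(C)C)C(C)C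
F2 | step 13 | 4-[(1S,4R,7Z)-1-(tert-butyldimethylsilyloxy)-8-iodo-4-(4-methoxybenzyloxy)-7-methyl-3-methylideneoct-7-en-1-yl]-5-hydroxy-3-[(triisopropylsilyloxy)methyl]furan-2(5H)-one (C6 epimers) | I/C=C(/C)CC[C@@H](OCc1ccc(OC)cc1)C(=C)C[C@H](O[Si](C)(C)C(C)(C)C)C2=C(CO[Si](C(C)C)(C(C)C)C(C)C)C(=O)OC2O
F3 | step 13 | methyl (2Z,4S,7R,10Z)-4-(tert-butyldimethylsilyloxy)-3-formyl-11-iodo-7-(4-methoxybenzyloxy)-10-methyl-6-methylidene-2-[(triisopropylsilyloxy)methyl]undeca-2,10-dienoate | I/C=C(/C)CC[C@@H](OCc1ccc(OC)cc1)C(=C)C[C@H](O[Si](C)(C)C(C)(C)C)/C(C=O)=C(\CO[Si](C(C)C)(C(C)C)C(C)C)C(=O)OC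
F4 | step 6 | ethyl (2R,5R,8Z)-2-hydroxy-9-iodo-5-(4-methoxybenzyloxy)-8-methyl-4-methylidenenon-8-enoate | I/C=C(/C)CC[C@@H](OCc1ccc(OC)cc1)C(=C)C[C@@H](O)C(=O)OCC
F5 | step 6 | ethyl (2S,5R,8Z)-9-iodo-5-(4-methoxybenzyloxy)-8-methyl-4-methylidene-2-(4-nitrobenzoyloxy)non-8-enoate | I/C=C(/C)CC[C@@H](OCc1ccc(OC)cc1)C(=C)C[C@H](OC(=O)c2ccc(cc2)[N+](=O)[O-])C(=O)OCC
F6 | step 9 | β-keto dimethylsulfoxonium ylide, (3S,6R,9Z)-3-(tert-butyldimethylsilyloxy)-1-(dimethyloxosulfanylidene)-10-iodo-6-(4-methoxybenzyloxy)-9-methyl-5-methylidenedec-9-en-2-one | I/C=C(/C)CC[C@@H](OCc1ccc(OC)cc1)C(=C)C[C@H](O[Si](C)(C)C(C)(C)C)C(=O)C=S(C)(C)=O
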